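A direct plan would hydroxylate 2,5-dibromoanisole to 3,6-dibromo-2-methoxyphenol A1 (lithiation, borylation, oxidation) and alkylate it to the aryloxyacetate A2;
it would then grow the second ring from that chain: Claisen condensation to keto ester A3, Michael addition to acrolein (keto aldehyde A4),
aldol closure with decarboxylation to the 2-aryloxycyclohexenone A5, silyl dienol ether A6 and DDQ dehydrogenation to the 2-aryloxyphenol A7;
dibromination to A8 and BBr3 demethylation would finish it.
Its weakest part would be the chain-building run from A2 to A7: five steps that would only assemble an unsubstituted phenol ring, through an acrolein Michael addition open to polymerisation and double addition.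
The aldol ring closure would rest on enolisation at the less acidic ArOCH2 carbon of a sensitive keto aldehyde, so the closure would be left to chance.
The dibromination would fall on late material (A7), where the free hydroxyl would have to out-direct the diaryl ether oxygen and the reaction stop at two bromines.

**Plan of the new route**
Ring A is the 3,5-dibromo-2-hydroxyphenoxy ring (OH on C1, ether oxygen on C6); ring B is the 3,6-dibromo-2-hydroxyphenyl ring (C1' on the ether oxygen, Br on C2' and C5', OH on C6').
The retrosynthesis cuts ring B itself at C1'–C2' and C5'–C6' and ties C6' back to the hydroxyl oxygen of ring A; this gives 2,5-dibromothiophene 1,1-dioxide and a 6,8-dibromo-1,4-benzodioxin-2-one.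
The feature that allows this: ring B is a 3,6-dibromocatechol, so C2'(Br)–C3'H=C4'H–C5'(Br) is the symmetric carbon chain of 2,5-dibromothiophene, and C1' and C6' sit on the two catechol oxygens of ring A just as C3 and C2 of the benzodioxinone do.
Ring A is present from the start (a commercial catechol monoether, brominated under control of its free hydroxyl, then lactonised); ring B arises last, in one operation: Diels–Alder reaction of the lactone's ketene silyl acetal, loss of SO2, and aromatisation in which the phenoxide of ring A is the leaving group.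
Nothing is built chain-wise or dehydrogenated, no aldol closure is left open, the diaryl ether C–O bond is never made by a coupling (it is the alkyl aryl ether bond of the starting material), and all four bromines are in the two building blocks, so no late bromination occurs.

Key step: step 4

Remark: the target is achiral, so no stereocentre has to be set; the stereocentres of the transient intermediates 7 and 8 vanish on aromatisation.

Step 1
Reactants: 1 2-(2-hydroxyphenoxy)acetic acid
Product: 2 2-(3,5-dibromo-2-hydroxyphenoxy)acetic acid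
Conditions: Br2 (2.05 equiv), AcOH, 15 °C → rt
Reagents that add atoms: bromine BrBr
Why: Electrophilic aromatic bromination, in which the free hydroxyl is the strongest donor and should send the two bromines to its para and its one free ortho position, on the first and cheapest intermediate, where the substitution pattern can be proved before anything is invested.

Step 2
Reactants: 2 2-(3,5-dibromo-2-hydroxyphenoxy)acetic acid
Product: 3 6,8-dibromo-2,3-dihydro-1,4-benzodioxin-2-one
Conditions: p-TsOH·H2O (5 mol %), toluene, reflux (Dean–Stark)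
Reagents that add atoms: none
Why: Acid-catalysed intramolecular Fischer esterification (lactonisation) to a six-membered ring with azeotropic removal of water; the connectivity of 1 alone decides that the oxygen flanked by bromine becomes the acyl oxygen, the later leaving group.

Step 3
Reactants: 4 2,5-dibromothiophene
Product: 5 2,5-dibromothiophene 1,1-dioxide
Conditions: CF3CO3H [from urea·H2O2 (6 equiv) and (CF3CO)2O (5 equiv)], MeCN, 0 °C → rt
Reagents that add atoms: trifluoroperacetic acid OOC(=O)C(F)(F)F (made in the flask from urea–hydrogen peroxide NC(N)=O.OO and trifluoroacetic anhydride O=C(OC(=O)C(F)(F)F)C(F)(F)F; it supplies both sulfone oxygens)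
Why: Electrophilic oxidation at sulfur by a peracid strong enough for the bromine-deactivated thiophene, which should take the transient S-oxide on to the S,S-dioxide before it can dimerise, while the two α-bromines slow the Diels–Alder dimerisation of the product.

Step 4 (key step)
Reactants: 3 6,8-dibromo-2,3-dihydro-1,4-benzodioxin-2-one; 5 2,5-dibromothiophene 1,1-dioxide
Product: 10 2,4-dibromo-1-(tert-butyldimethylsilyloxy)-6-[3,6-dibromo-2-(tert-butyldimethylsilyloxy)phenoxy]benzene (bis-silyl ether of the target), via ketene silyl acetal 6 (not isolated), via bicyclic sulfone cycloadduct 7 (not isolated), via cis-dihydrodibenzodioxin silyl ketal 8 (not isolated), via monosilyl ether phenol 9 (not isolated)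
Conditions: TBSOTf (2.4 equiv), i-Pr2NEt (3 equiv), toluene, 0 °C → rt; then 5 (1.3 equiv, in portions), rt → 70 °C; NaHCO3 work-up
Reagents that add atoms: tert-butyldimethylsilyl triflate CC(C)(C)[Si](C)(C)OS(=O)(=O)C(F)(F)F
Why: Proposed new method: soft enolisation (silyl triflate and hindered amine, as used for 1,4-dioxan-2-ones before Ireland–Claisen rearrangements) should turn lactone 3 into the cyclic ketene silyl acetal 6, whose C2=C3 bond carries three oxygens and is a high-HOMO dienophile for the LUMO-lowered diene 5 in an inverse-electron-demand Diels–Alder reaction across C2 and C5 of the thiophene dioxide (intermolecular [4+2], the mode by which ring B closes, forming C1'–C2' and C5'–C6'). The bicyclic sulfone 7 should lose SO2 by cheletropic extrusion to the cis-dihydrodibenzodioxin 8, in which the former lactone carbon is a mixed silyl aryl ketal next to a diene. Heterolysis of its bond to the oxygen of ring A (a 2,4-dibromophenoxide, a far better nucleofuge than a silanolate) gives a silyloxy-stabilised arenium ion that loses the neighbouring proton, so ring B aromatises, the dioxin ring opens and the phenol 9 of ring A is unveiled and silylated by the excess reagent to 10. The closest known reaction types are the benzannulation of halogenated thiophene 1,1-dioxides with enamines or enol ethers (Diels–Alder, SO2 extrusion, loss of amine or alcohol) and the cycloaddition of ketene acetals to 2-pyrones with loss of CO2 and alcohol. The stereocentres of 7 and 8 (racemic, cis ring fusion from suprafacial addition, endo or exo without consequence) are all erased, and no regiochemical question arises because 5 is C2v-symmetric. The step needs [4+2] to beat Michael-type or [2+2] addition, which attack at a diene terminus (it generates an allylic α-sulfonyl carbanion that closes on the oxocarbenium carbon) should favour, and loss of phenoxide to beat loss of silanol, which the leaving-group abilities secure.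

Step 5
Reactants: 10 bis-silyl ether of the target
Product: 11 3,6-dibromo-2-(3,5-dibromo-2-hydroxyphenoxy)phenol (target)
Conditions: HF·pyridine, THF, 0 °C → rt
Reagents that add atoms: none
Why: Fluoride-mediated cleavage of both aryl silyl ethers, driven by the strong Si–F bond, under conditions that offer the aryl bromides and the diaryl ether no reaction path.

**Compound list**
1 | 2-(2-hydroxyphenoxy)acetic acid | OC(=O)COc1ccccc1O | starting material
2 | 2-(3,5-dibromo-2-hydroxyphenoxy)acetic acid | OC(=O)COc1cc(Br)cc(Br)c1O | intermediate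
3 | 6,8-dibromo-2,3-dihydro-1,4-benzodioxin-2-one | O=C1COc2cc(Br)cc(Br)c2O1 | intermediate
4 | 2,5-dibromothiophene | Brc1ccc(Br)s1 | starting material
5 | 2,5-dibromothiophene 1,1-dioxide | O=S1(=O)C(Br)=CC=C1Br | intermediate
6 | tert-butyl[(6,8-dibromo-1,4-benzodioxin-2-yl)oxy]dimethylsilane (ketene silyl acetal) | CC(C)(C)[Si](C)(C)OC1=COc2cc(Br)cc(Br)c2O1 | intermediate
7 | 1,4,6,8-tetrabromo-4a-(tert-butyldimethylsilyloxy)-1,4,4a,10a-tetrahydro-1,4-epithiodibenzo[b,e][1,4]dioxin S,S-dioxide (racemic, cis ring fusion, endo/exo not defined, so no configuration is written) | O=S1(=O)C2(Br)C=CC1(Br)C3(O[Si](C)(C)C(C)(C)C)Oc4c(Br)cc(Br)cc4OC23 | intermediate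
8 | cis-1,4,6,8-tetrabromo-4a-(tert-butyldimethylsilyloxy)-4a,10a-dihydrodibenzo[b,e][1,4]dioxin (racemic, one enantiomer drawn) | BrC1=CC=C(Br)[C@@]2(O[Si](C)(C)C(C)(C)C)Oc3c(Br)cc(Br)cc3O[C@@H]12 | intermediate
9 | 2,4-dibromo-6-[3,6-dibromo-2-(tert-butyldimethylsilyloxy)phenoxy]phenol | Oc1c(Br)cc(Br)cc1Oc1c(Br)ccc(Br)c1O[Si](C)(C)C(C)(C)C | intermediate
10 | 2,4-dibromo-1-(tert-butyldimethylsilyloxy)-6-[3,6-dibromo-2-(tert-butyldimethylsilyloxy)phenoxy]benzene | CC(C)(C)[Si](C)(C)Oc1c(Br)cc(Br)cc1Oc1c(Br)ccc(Br)c1O[Si](C)(C)C(C)(C)C | intermediate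
11 | 3,6-dibromo-2-(3,5-dibromo-2-hydroxyphenoxy)phenol (achiral) | Oc1c(Br)cc(Br)cc1Oc1c(Br)ccc(Br)c1O | target

**Step count**
Total: 5 steps. Longest linear sequence: 4 steps (steps 1, 2, 4 and 5 from 1); step 3 is a one-step branch from 4.

**Steps most likely to fail**

Step 4 (proposed new method). Several processes could defeat it:
- the ketene acetal may add to the diene stepwise (Michael-type or [2+2]) and not by [4+2];
- the amine may degrade the diene;
- the liberated phenol may protodesilylate the ketene acetal faster than it is silylated;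
- silanol may be lost in place of ring opening, so that the dioxin ring stays closed (the crude product should then be handled as a potential polybrominated dioxin).

Fallback by known chemistry, setting out from 5: a Diels–Alder reaction with vinylene carbonate (O=C1OC=CO1; toluene, 120 °C, sealed tube) would give the bicyclic sulfone 4,7-dibromo-3a,4,7,7a-tetrahydro-4,7-epithio-1,3-benzodioxol-2-one S,S-dioxide F1, which should lose SO2 in the flask to cis-4,7-dibromo-3a,7a-dihydro-1,3-benzodioxol-2-one F2. Dehydrogenation (DDQ, chlorobenzene, reflux) would give 4,7-dibromo-1,3-benzodioxol-2-one F3, and mild hydrolysis (NaHCO3, aqueous MeOH) 3,6-dibromocatechol F4. This symmetric catechol (in excess, K2CO3, DMF, 60 °C) would displace fluoride from commercial 2,4-dibromo-6-fluorobenzaldehyde (O=Cc1c(F)cc(Br)cc1Br; SNAr activated by the ortho formyl group) to give 2,4-dibromo-6-(3,6-dibromo-2-hydroxyphenoxy)benzaldehyde F5. A Dakin oxidation (mCPBA, CH2Cl2; then K2CO3, MeOH) through 2,4-dibromo-6-(3,6-dibromo-2-hydroxyphenoxy)phenyl formate F6 would come back to the route at 11.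

Step 3. Oxidation of the electron-poor sulfur may stall, the S-oxide may dimerise, or the dioxide may decompose during work-up. Fallback, setting out from 4: double bromine–lithium exchange (n-BuLi, THF, −78 °C) and silylation (Me3SiCl) would give 2,5-bis(trimethylsilyl)thiophene F7, an electron-rich thiophene that mCPBA (CH2Cl2, rt) should oxidise cleanly to 2,5-bis(trimethylsilyl)thiophene 1,1-dioxide F8. Ipso-bromodesilylation (Br2, AgBF4, CH2Cl2) would then come back to the route at 5.

Step 2. The activated aryl lactone may reopen with moisture during isolation, or the acid may esterify intermolecularly to oligomers. Fallback, setting out from 2: exhaustive silylation (TBSCl, imidazole, DMF) would give tert-butyldimethylsilyl 2-[3,5-dibromo-2-(tert-butyldimethylsilyloxy)phenoxy]acetate F9, and enolisation with in situ silylation (LiN(SiMe3)2, TBSCl, THF, −78 °C) the open-chain ketene bis(silyl) acetal F10. With 5 under the thermal conditions of step 4 this should pass through the bicyclic sulfone F11 and, after loss of SO2, 1,4-dibromo-5-aryloxy-6,6-bis(silyloxy)cyclohexa-1,3-diene F12. The only path of F12 to an arene is loss of tert-butyldimethylsilanol, which comes back to the route at 10 without any lactone.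

**Further compounds**
F1 | step 4 | 4,7-dibromo-3a,4,7,7a-tetrahydro-4,7-epithio-1,3-benzodioxol-2-one S,S-dioxide | O=C1OC2C(O1)C3(Br)C=CC2(Br)S3(=O)=O
F2 | step 4 | cis-4,7-dibromo-3a,7a-dihydro-1,3-benzodioxol-2-one (meso) | O=C1O[C@H]2[C@@H](O1)C(Br)=CC=C2Br
F3 | step 4 | 4,7-dibromo-1,3-benzodioxol-2-one | O=C1Oc2c(Br)ccc(Br)c2O1
F4 | step 4 | 3,6-dibromobenzene-1,2-diol | Oc1c(Br)ccc(Br)c1O
F5 | step 4 | 2,4-dibromo-6-(3,6-dibromo-2-hydroxyphenoxy)benzaldehyde | O=Cc1c(Br)cc(Br)cc1Oc1c(Br)ccc(Br)c1O
F6 | step 4 | 2,4-dibromo-6-(3,6-dibromo-2-hydroxyphenoxy)phenyl formate | O=COc1c(Br)cc(Br)cc1Oc1c(Br)ccc(Br)c1O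
F7 | step 3 | 2,5-bis(trimethylsilyl)thiophene | C[Si](C)(C)c1ccc(s1)[Si](C)(C)C
F8 | step 3 | 2,5-bis(trimethylsilyl)thiophene 1,1-dioxide | C[Si](C)(C)C1=CC=C([Si](C)(C)C)S1(=O)=O
F9 | step 2 | tert-butyldimethylsilyl 2-[3,5-dibromo-2-(tert-butyldimethylsilyloxy)phenoxy]acetate | CC(C)(C)[Si](C)(C)OC(=O)COc1cc(Br)cc(Br)c1O[Si](C)(C)C(C)(C)C
F10 | step 2 | 1,1-bis(tert-butyldimethylsilyloxy)-2-[3,5-dibromo-2-(tert-butyldimethylsilyloxy)phenoxy]ethene | CC(C)(C)[Si](C)(C)OC(O[Si](C)(C)C(C)(C)C)=COc1cc(Br)cc(Br)c1O[Si](C)(C)C(C)(C)C
F11 | step 2 | Diels–Alder adduct of F10 and 5 (1,4-dibromo-7-thiabicyclo[2.2.1]hept-2-ene 7,7-dioxide with the aryloxy group on C6 and two silyloxy groups on C5; racemic, configuration not defined) | O=S1(=O)C2(Br)C=CC1(Br)C(O[Si](C)(C)C(C)(C)C)(O[Si](C)(C)C(C)(C)C)C2Oc3cc(Br)cc(Br)c3O[Si](C)(C)C(C)(C)C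
F12 | step 2 | 1,4-dibromo-5-[3,5-dibromo-2-(tert-butyldimethylsilyloxy)phenoxy]-6,6-bis(tert-butyldimethylsilyloxy)cyclohexa-1,3-diene (racemic) | BrC1=CC=C(Br)C(O[Si](C)(C)C(C)(C)C)(O[Si](C)(C)C(C)(C)C)C1Oc2cc(Br)cc(Br)c2O[Si](C)(C)C(C)(C)C
A1 | direct plan | 3,6-dibromo-2-methoxyphenol | COc1c(O)c(Br)ccc1Br
A2 | direct plan | methyl 2-(3,6-dibromo-2-methoxyphenoxy)acetate | COC(=O)COc1c(Br)ccc(Br)c1OC
A3 | direct plan | tert-butyl 4-(3,6-dibromo-2-methoxyphenoxy)-3-oxobutanoate | CC(C)(C)OC(=O)CC(=O)COc1c(Br)ccc(Br)c1OC
A4 | direct plan | tert-butyl 2-[2-(3,6-dibromo-2-methoxyphenoxy)acetyl]-5-oxopentanoate (racemic) | CC(C)(C)OC(=O)C(CCC=O)C(=O)COc1c(Br)ccc(Br)c1OC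
A5 | direct plan | 2-(3,6-dibromo-2-methoxyphenoxy)cyclohex-2-en-1-one | O=C1CCCC=C1Oc1c(Br)ccc(Br)c1OC
A6 | direct plan | {[6-(3,6-dibromo-2-methoxyphenoxy)cyclohexa-1,5-dien-1-yl]oxy}trimethylsilane | C[Si](C)(C)OC1=CCCC=C1Oc1c(Br)ccc(Br)c1OC
A7 | direct plan | 2-(3,6-dibromo-2-methoxyphenoxy)phenol | Oc1ccccc1Oc1c(Br)ccc(Br)c1OC
A8 | direct plan | 2,4-dibromo-6-(3,6-dibromo-2-methoxyphenoxy)phenol | Oc1c(Br)cc(Br)cc1Oc1c(Br)ccc(Br)c1OC
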